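Amounts come first here: the substrate charge stays at 0.050 M while the reagent charge moves, so these flasks differ by one ratio.

| setting | Friday's | Sunday's | Tuesday's | violet | blue | amber |
|---|---|---|---|---|---|---|
| substrate | 0.050 M | 0.050 M | 0.050 M | 0.050 M | 0.050 M | 0.050 M |
| reagent | 0.073 M | 0.11 M | 0.21 M | 0.120 M | 0.0600 M | 0.240 M |
| remark | run made earlier | run made earlier | run made earlier |  |  |  |
| time |  |  |  | 6.0 min | 6.0 min | 6.0 min |

| run | time / min | substrate / % | product / % |
|---|---|---|---|
| Friday's | 0.500 | 29.1 | 62.7 |
| Friday's | 1.50 | 5.0 | 85.5 |
| Friday's | 3.00 | 0.9 | 90.5 |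
| Friday's | 4.00 | 0.6 | 90.9 |
| Friday's | 6.00 | 0.2 | 92.7 |
| Sunday's | 1.33 | 2.5 | 88.8 |
| Sunday's | 2.50 | 0.5 | 93.2 |
| Sunday's | 4.00 | 0 | 93.8 |
| Sunday's | 5.00 | 1.2 | 94.2 |
| Sunday's | 6.00 | 0.6 | 95.1 |
| Tuesday's | 0.500 | 12.2 | 81.6 |
| Tuesday's | 0.833 | 3.2 | 89.8 |
| Tuesday's | 1.50 | 0.7 | 93.4 |
| Tuesday's | 3.00 | 0 | 94.7 |
| Tuesday's | 6.00 | 0 | 96.9 |

(readings scatter by 0.5 percentage points)

* which of these there is most of at the end, counted by the substrate in it, violet (product / substrate)
* which of these there is most of at the end, counted by the substrate in it, blue (product / substrate)
* which of these there is most of at the end, counted by the substrate in it, amber (product / substrate)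
* amount of the one of these that there is most of at the end, in percent of the substrate charged, violet
* amount of the one of these that there is most of at the end, in percent of the substrate charged, blue
* amount of the one of these that there is most of at the end, in percent of the substrate charged, amber

- a reading of substrate is of its free form alone

For blue 1.20 is that ratio, E, the equivalents of reagent: reagent charged per substrate charged. Violet has 2.40 and amber 4.80.

Friday's 92.7 % of product rules out two reagent per substrate, which would take 0.0927 M, more than the 0.073 M charged. I therefore take one to one, and E reads as a ceiling: product stays at or below the smaller of E and one, as a share of the substrate charged. In violet, blue and amber E is above one, so substrate is the limiting reagent.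

The ceiling does not give the yield. At 6.00 min Friday's run, with E at 1.46, reads 0.2 % of substrate, yet product falls short of the charge by 7.30 %, so the rest of that shortfall sits in a form the readings do not show. Tuesday's run, with E at 4.20, falls short by less, 3.10 %. With substrate held at 0.050 M, I draw a power line through these two runs:

n = ln(Friday's shortfall / Tuesday's shortfall) / ln(Tuesday's E / Friday's E) = 0.811

shortfall at E = Friday's shortfall × (Friday's E / E)^n

Sunday's run tests it: the line gives 5.24 %, the reading 4.90 %, and readings scatter by 0.5 percentage points. My reckoning for product at 6.0 min is 95.1 % for violet, 91.4 % for blue and 97.2 % for amber.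

The forecast gives 95.2 %, 90.3 % and 97 %, lower than mine for blue, where it counts about 1% of free substrate left by the thin excess of reagent on top of about 8% in the hidden form, and adds: “Any reagent loss would lower this”.

The flasks give product in violet at 95.5 %, product in blue at 91.8 % and product in amber at 97.1 %.

    substrate + reagent → product, rate k1*[substrate]*[reagent]^0.5 (k = 0.156 M⁻⁰·⁵ s⁻¹)
    substrate ⇌ dormant form (K = 1.90, k = 0.00499 s⁻¹)

In blue at 6.00 min the making of product has a substrate half-life of 0.62 min, while the slowest mode of the whole flask has a longer one, 5.53 min. Blue then holds 7.29 % as dormant form, more than its 0.887 % of substrate. Its shortfall at E of 1.20 is 8.20 %, against 8.56 % from my line. A neighbour of blue charged with 0.036 M of reagent has E of 0.720, below one, which puts its ceiling at 72.0 %; it holds 72.0 % of product with 0 % of its reagent left.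

(The data are simulated from invented constants, and the scatter is random.)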